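**Two ceilings.** Product in these flasks is reckoned against two amounts, and the lower one is the reckoning for the end. The first is the reagent ceiling, reagent charge over substrate charge, as each product takes one reagent: 60.0% in winter, 120% at midnight. Where it is the lower, reagent is the limiting reagent. The second is the conversion the chain reaches by the stopping time.

| setting | south-east | south | winter | midnight |
|---|---|---|---|---|
| substrate | 0.10 M | 0.10 M | 0.10 M | 0.10 M |
| reagent | 0.088 M | 0.19 M | 0.0600 M | 0.120 M |
| initiator | 15 mM | 15 mM | 15 mM | 15 mM |
| remark | run made earlier | run made earlier |  |  |
| time |  |  | 50 min | 15 min |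

- south-east (time / min: product / %, substrate / %): 0.417: 1.3, 99.1; 1.00: 3.8, 96.5; 2.00: 7.8, 91.9; 3.00: 11.1, 88.9; 5.00: 17.9, 81.6; 6.00: 20.5, 79.1; 8.00: 26.2, 73.8
- south (time / min: product / %, substrate / %): 0.417: 1.8, 98.1; 1.00: 4.4, 96.6; 2.00: 7.7, 92.0; 3.00: 11.9, 89.1; 5.00: 17.5, 82.5; 6.00: 20.8, 78.8; 8.00: 25.8, 73.4

(readings scatter by 0.3 percentage points)

- percentages count the substrate that a species holds: one ended chains B counts as two
- the analysis behind the earlier runs scatters by 0.3 percentage points, standard deviation
- what may be going on: 2 initiating radical -> ended chains A; substrate + initiating radical <-> chain carrier; reagent + chain carrier -> product + initiating radical; initiator -> 2 initiating radical; 2 chain carrier -> ended chains B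

1. which one finishes higher in amount of product, in percent of the substrate charged ("neither" within 2 percentage points) (winter / midnight / neither)
2. amount of product at the end, in percent of the substrate charged, winter
3. amount of product at the end, in percent of the substrate charged, midnight

**Fraction left.** South-east and south read 26.2% and 25.8% of product at 8.00 min, though south holds twice the reagent, so these runs are reckoned as pseudo-first-order in substrate. The logarithm of the fraction left, per minute and averaged over both runs, is 0.0420 min⁻¹ by 2.00 min and 0.0383 min⁻¹ by 8.00 min. Read as an exponential fade, this gives a loose fade constant of 0.0290 min⁻¹ and a total of 1.49: the chain reserve, the logarithm of the fraction left that the fading chain can spend. The reserve spent by a given time is the reserve times the share of the fade completed.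

Reckoned so, winter's conversion is 68.0%, above its ceiling by a ratio of 1.13, so winter is reckoned to end on the ceiling. Midnight's is 40.9%, at a ratio of 0.341 to its ceiling, so midnight is reckoned to end at that conversion.

**The forecast.** It names winter, with 58% for winter and 41% for midnight, setting winter under the ceiling as “the rate slows as reagent runs out”. The reckoning here differs on that point.

**The flask.** Of the two, winter finishes higher, at 60.0% against 41.7% for midnight.

    2 initiating radical → ended chains A (k = 8.30 × 10⁷ L mol⁻¹ s⁻¹)
    substrate + initiating radical ⇌ chain carrier (K = 69000 L mol⁻¹, k = 1.20 × 10⁵ L mol⁻¹ min⁻¹)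
    reagent + chain carrier → product + initiating radical (k = 70000 L mol⁻¹ s⁻¹)
    initiator → 2 initiating radical (k = 0.0400 min⁻¹)
    2 chain carrier → ended chains B (k = 3.00 × 10⁸ L mol⁻¹ s⁻¹)

At 10.6 min winter's chain carrier goes to product 170 times as fast as to ended chains B. At 50.0 min winter holds product 60.0%, reagent 0%, substrate 34.8% and ended chains B 5.21%.

**Second flask.** A neighbour flask is winter with 0.24 M of reagent: its ceiling is 240%, and the same reserve and time give 68.0%, the lower amount. The computed flask gives 73.2%.

All runs come from a simulation from invented constants, noise included.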